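**Plan**

- Atom numbers follow ent-kaurane (C18 = CH3 and C19 = OCH2 on C4; C6 and C7 = lactone C=O on C5 and C8; C20 = OCH2 on C10; C17 = CH2OH on C16). Cuts, in order: C17–O and C15=O (ring D enone chemistry), C13–C16 (ring D), then C13–C14 together with C8–C9 (ring C and, with it, the 7,20-lactone ring B), the O20–C7 ester, C10–C9, C4–CH3, and ring A (C3–C4, C5–C10).
- Forward: ring A by a catalytic asymmetric Diels–Alder reaction, C4 methylation and 6,19-lactone, C10 made quaternary by a Claisen rearrangement, acrylate on O20 and silyloxydiene on C10, intramolecular Diels–Alder reaction (rings B and C), vinyl-radical closure of ring D, then oxygenation at C11, C15 and C17.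
- Enabling feature: ring B is an ester O20–C7(=O)–C8 that ties C8 to the spiro carbon C10. A 2-propargylacrylate on O20 (C8=C14) is therefore held over a C9=C11(OSi)–C12=C13 diene on C10, and the C11 oxygen of the target is the diene's silyloxy group.
- Stereochemistry: C5 from a copper–bis(oxazoline) catalyst; C4 and C10 by relay (alkylation anti to the C5 carboxylate; Claisen on the convex face of the cis-lactone); C8 and C9 in the cycloaddition; C13 by the bridge; C11 by thermodynamic reduction; C16 by exo-face protonation.

Key step: step 19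

Remarks: 1, 3, 4 and 19 are taken as commercial. The "top face" of ring A is the face that carries C19, C6 and C20. The C10 configuration drawn for 6 to 15 is that of the endo adduct; it is erased in step 10, so the exo adduct converges.

Step 1
Reactants: 1 (2E)-penta-2,4-dien-1-ol
Product: 2 tert-butyl(dimethyl)[(2E)-penta-2,4-dien-1-yloxy]silane
Conditions: TBSCl, imidazole, CH2Cl2, 0 °C to rt
Reagents that add atoms: tert-butyl(chloro)dimethylsilane, CC(C)(C)[Si](C)(C)Cl
Why: Standard silylation of a primary alcohol, which keeps O20 masked until the 6,19-lactone is in place.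

Step 2
Reactants: 3 1,3-oxazolidin-2-one; 4 ethyl (2E)-4-chloro-4-oxobut-2-enoate
Product: 5 ethyl (2E)-4-oxo-4-(2-oxo-1,3-oxazolidin-3-yl)but-2-enoate
Conditions: LiCl, Et3N, THF, 0 °C to rt
Reagents that add atoms: none
Why: N-acylation of the oxazolidinone by the acid chloride gives the two-point-binding fumarate dienophile.

Step 3
Reactants: 2 tert-butyl(dimethyl)[(2E)-penta-2,4-dien-1-yloxy]silane; 5 ethyl (2E)-4-oxo-4-(2-oxo-1,3-oxazolidin-3-yl)but-2-enoate
Product: 6 ethyl (1S,5S,6S)-5-[(tert-butyldimethylsilyloxy)methyl]-6-(2-oxo-1,3-oxazolidine-3-carbonyl)cyclohex-3-ene-1-carboxylate (ester trans and CH2OTBS cis to the acyl group)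
Conditions: [Cu((R,R)-t-Bu-box)](SbF6)2 (10 mol %), CH2Cl2, −20 °C to rt
Reagents that add atoms: none
Why: Bis(oxazoline)–copper-catalysed Diels–Alder reaction in which the imide chelates the square-planar divalent copper centre in its s-cis form, the tert-butyl group of the (R,R) ligand blocks the Re face of C5 so the diene adds to the Si face, the substituted diene terminus bonds "ortho" to the chelated acyl group (C10–C5, C3–C4) and endo addition places CH2OTBS cis to it.

Step 4
Reactants: 6 Diels–Alder adduct
Product: 7 ethyl 3-[(tert-butyldimethylsilyloxy)methyl]-2-(2-oxo-1,3-oxazolidine-3-carbonyl)cyclohexane-1-carboxylate (same relative and absolute configuration as 6)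
Conditions: H2 (1 atm), 10 % Pd/C, EtOAc, rt
Reagents that add atoms: none
Why: Heterogeneous hydrogenation saturates the C1=C2 alkene before any other C=C is present and creates no stereocentre.

Step 5
Reactants: 7 saturated imide
Product: 9 2-(ethoxycarbonyl)-6-[(tert-butyldimethylsilyloxy)methyl]cyclohexane-1-carboxylic acid (C6 acid; C19 ester trans; C20 arm cis), via peroxy acid 8 (not isolated)
Conditions: LiOH, H2O2, THF/H2O, 0 °C; then aq. Na2SO3; aq. HCl to pH 3
Reagents that add atoms: hydrogen peroxide, OO
Why: Lithium hydroperoxide attacks the exocyclic imide carbonyl selectively and the peroxy acid is reduced by sulfite, which frees the C6 acid without touching the ethyl ester or epimerizing C5.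

Step 6
Reactants: 9 hemiester acid
Product: 11 2-(ethoxycarbonyl)-2-methyl-6-[(tert-butyldimethylsilyloxy)methyl]cyclohexane-1-carboxylic acid (CO2Et cis and CH3 trans to the C6 acid), via dilithium enolate carboxylate 10 (not isolated)
Conditions: LiN(i-Pr)2 (2.3 equiv), THF, −78 to −20 °C; MeI, −78 to 0 °C; aq. HCl
Reagents that add atoms: iodomethane, CI
Why: Hemiester dianion alkylation in which the second deprotonation occurs at C4 (ester α-carbon), the C5 carboxylate sits axial to avoid allylic strain with the enolate and MeI enters anti to it, so the quaternary C4 centre forms with CH3 trans and CO2Et cis to C6.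

Step 7
Reactants: 11 methylated hemiester
Product: 13 cis-fused 7-[(tert-butyldimethylsilyloxy)methyl]-3a-methylhexahydro-2-benzofuran-1(3H)-one (6,19-lactone; CH2OTBS on the lactone face), via hydroxy acid 12 (not isolated)
Conditions: LiBHEt3 (3.5 equiv), THF, 0 °C to rt; aq. HCl to pH 4; then PhMe, 60 °C
Reagents that add atoms: none
Why: LiBHEt3 reduces the neopentyl ester but not the lithium carboxylate, and the cis γ-hydroxy acid then lactonizes (5-exo-trig acyl substitution) to the cis-fused 6,19-lactone while O20 is still silylated.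

Step 8
Reactants: 13 lactone silyl ether
Product: 14 cis-fused 7-(hydroxymethyl)-3a-methylhexahydro-2-benzofuran-1(3H)-one
Conditions: HF·pyridine, pyridine, THF, 0 °C to rt
Reagents that add atoms: none
Why: Buffered fluoride cleavage of the primary silyl ether under non-basic conditions that should not move the lactone onto O20.

Step 9
Reactants: 14 hydroxy lactone
Product: 15 cis-fused 3a-methyl-1-oxooctahydro-2-benzofuran-7-carbaldehyde (C20 aldehyde on C10)
Conditions: Dess–Martin periodinane, CH2Cl2, rt
Reagents that add atoms: none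
Why: Dess–Martin oxidation of the primary alcohol under neutral conditions, where epimerization at C10 is harmless because that centre is rebuilt in step 10.

Step 10
Reactants: 15 lactone aldehyde
Product: 18 7-allyl-3a-methyl-1-oxooctahydro-2-benzofuran-7-carbaldehyde (CHO on the lactone face; allyl on the face of the 3a-methyl group and H-7a), via diallyl acetal 16 (not isolated), via allyl enol ether 17 (not isolated)
Conditions: allyl alcohol (3 equiv), p-TsOH·H2O (2 mol %), p-cymene, 110 to 175 °C, Dean–Stark
Reagents that add atoms: allyl alcohol, C=CCO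
Why: Acetalization, loss of allyl alcohol to the allyl enol ether and Claisen [3,3] rearrangement make C10 quaternary, and the new C–C bond should form equatorially on the convex face, anti to the axial C19–O arm of the cis-lactone, so the allyl group (C9, C11, C12) ends trans and CHO (C20) cis to C6.

Step 11
Reactants: 19 diethyl 2-(prop-2-yn-1-yl)propanedioate
Product: 20 2-(prop-2-yn-1-yl)propanedioic acid
Conditions: KOH, EtOH/H2O, rt; then aq. HCl
Reagents that add atoms: potassium hydroxide, [K+].[OH-]
Why: Plain saponification of both malonate esters.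

Step 12
Reactants: 20 2-(prop-2-yn-1-yl)propanedioic acid
Product: 21 2-methylidenepent-4-ynoic acid
Conditions: (CH2O)n, Et2NH, EtOAc, reflux
Reagents that add atoms: formaldehyde (as paraformaldehyde), C=O
Why: Mannich methylenation with decarboxylation (Knoevenagel–Doebner type) turns a monosubstituted malonic acid into the 2-substituted acrylic acid that carries C8, C14, C15, C16 and C17.

Step 13
Reactants: 21 2-methylidenepent-4-ynoic acid
Product: 22 2-methylidenepent-4-ynoyl chloride
Conditions: (COCl)2, DMF (cat.), CH2Cl2, 0 °C to rt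
Reagents that add atoms: oxalyl chloride, ClC(=O)C(Cl)=O
Why: Vilsmeier-catalysed conversion of the acid into its chloride, which is used crude.

Step 14
Reactants: 18 allyl aldehyde; 22 2-methylidenepent-4-ynoyl chloride
Product: 24 (7-allyl-3a-methyl-1-oxooctahydro-2-benzofuran-7-yl)methyl 2-methylidenepent-4-ynoate (O20 acrylate; configuration of 18), via aluminium alkoxide 23 (not isolated)
Conditions: i-Bu2AlH (1.05 equiv), CH2Cl2, −78 °C; then pyridine, DMAP, 22, −78 to −20 °C
Reagents that add atoms: none
Why: One-pot reductive acylation in which i-Bu2AlH reduces the aldehyde faster than the hindered lactone at −78 °C and the aluminium alkoxide is acylated in situ, so a free C20 alcohol that could transesterify onto C6 is never present.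

Step 15
Reactants: 24 allyl ester
Product: 26 (3a-methyl-1-oxo-7-(2-oxoethyl)octahydro-2-benzofuran-7-yl)methyl 2-methylidenepent-4-ynoate (C11 aldehyde), via diol 25 (not isolated)
Conditions: K2OsO4·2H2O (2 mol %), NaIO4, 2,6-lutidine, dioxane/H2O, rt
Reagents that add atoms: sodium periodate, [Na+].[O-]I(=O)(=O)=O; potassium osmate dihydrate (oxygen carrier), O.O.[K+].[K+].[O-][Os](=O)(=O)[O-]
Why: Lemieux–Johnson cleavage in which the osmate dihydroxylates the electron-rich monosubstituted alkene in preference to the acrylate and the alkyne, and periodate cleaves the diol to the aldehyde.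

Step 16
Reactants: 26 C11 aldehyde
Product: 27 [7-(2-hydroxybut-3-en-1-yl)-3a-methyl-1-oxooctahydro-2-benzofuran-7-yl]methyl 2-methylidenepent-4-ynoate (both C11 epimers)
Conditions: CH2=CHMgBr, THF, −78 °C
Reagents that add atoms: vinylmagnesium bromide, C=C[Mg]Br
Why: Grignard 1,2-addition to the aldehyde, the most electrophilic carbonyl at −78 °C, adds C12 and C13 and creates a carbinol centre that is removed in step 17.

Step 17
Reactants: 27 allylic alcohol
Product: 28 [3a-methyl-1-oxo-7-(2-oxobut-3-en-1-yl)octahydro-2-benzofuran-7-yl]methyl 2-methylidenepent-4-ynoate (vinyl ketone)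
Conditions: Dess–Martin periodinane, CH2Cl2, 0 °C
Reagents that add atoms: none
Why: Dess–Martin oxidation of the allylic alcohol to the vinyl ketone under neutral conditions.

Step 18
Reactants: 28 vinyl ketone
Product: 29 {7-[(1Z)-2-(tert-butyldimethylsilyloxy)buta-1,3-dien-1-yl]-3a-methyl-1-oxooctahydro-2-benzofuran-7-yl}methyl 2-methylidenepent-4-ynoate
Conditions: TBSOTf, Et3N, CH2Cl2, −78 to 0 °C
Reagents that add atoms: tert-butyldimethylsilyl trifluoromethanesulfonate, CC(C)(C)[Si](C)(C)OS(=O)(=O)C(F)(F)F
Why: Soft enolization toward C9, the only α-CH2 of the ketone, gives the cross-conjugated silyl dienol ether, and the Z enol ether (C10 trans to the vinyl group) is favoured, which puts C10 on the outside of the diene.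

Step 19
Reactants: 29 silyloxydiene acrylate
Product: 31 keto dilactone with rings A, B and C (ring A with its 6,19-lactone spiro-linked at C10 to δ-lactone ring B; ring B cis-fused to cyclohexanone ring C; C11 ketone; propargyl on C8; H-9 cis to the propargyl group and syn to C5), via cycloadduct silyl enol ether 30 (not isolated)
Conditions: PhMe (0.01 M), BHT, 185 °C, sealed tube; then 1 M HCl, THF, rt
Reagents that add atoms: none
Why: Heating brings the C8=C14 acrylate, held to C10 by the C20–O–C7(=O) ester, over the (Z)-2-silyloxydiene C9=C11(OTBS)–C12=C13, and a concerted, asynchronous thermal [4+2] cycloaddition forms C13–C14 and C8–C9 together, after which acid unmasks the C11 ketone. The closest known reaction type is the ester-tethered type 1 intramolecular Diels–Alder reaction of dienyl 2-substituted acrylates that gives cyclohexene-fused δ-lactones. Ring C closes as the six-membered cycloadduct ring, and ring B closes at the same time as the six-membered ring spanned by the four-atom tether (fused 6,6 mode), helped by the gem-dialkyl effect of quaternary C10. At C8 and C9 the tether carbonyl C7 should sit endo and the propargyl group exo, because in the exo-tether arrangement one ring A carbon must eclipse C9=C11 and clash with the cis OTBS group (allylic 1,3-strain); with C10 on the outside of the diene this gives C7 and C10 cis on ring C, that is H-9 cis to C15. The facial selectivity relative to C10 has the same origin: the bulky C5 branch of ring A lies anti to the diene while C1 and C20 straddle it, so the dienophile bonds to the face of C9 that leaves H-9 syn to C5, as in the target. The step needs tether-enforced regiochemistry (C9 to C8, against the electronic bias of the silyloxydiene), reaction of the acrylate and not of the unactivated alkyne, and survival of the silyl dienol ether; the short tether, BHT, high dilution and acid-free glassware should secure these.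

Step 20
Reactants: 31 keto dilactone
Product: 32 enone (C11 ketone conjugated with C12=C13; otherwise as 31)
Conditions: IBX, DMSO, 70 °C
Reagents that add atoms: none
Why: IBX α,β-dehydrogenation of the ketone, where only the C12 enol has a β-hydrogen (on C13) because C8 and C10 are quaternary, so a single enone should form.

Step 21
Reactants: 32 enone
Product: 34 11-oxo-16-ene compound (ring D closed through C13–C16 as a bicyclo[3.2.1]octane; exocyclic C16=C17; C15 is CH2), via vinylstannane 33 (not isolated)
Conditions: Bu3SnH, AIBN, PhH, 80 °C (slow addition); then HCl (Et2O), CH2Cl2, 0 °C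
Reagents that add atoms: none
Why: The stannyl radical adds to the terminal alkyne carbon C17 and the C16 vinyl radical closes ring D by 5-exo-trig attack on C13, the β-carbon of the enone, which fixes C13 because the C15 arm can only bridge the face of ring C that it occupies; HCl then protodestannylates the vinylstannane.

Step 22
Reactants: 34 11-oxo-16-ene compound
Product: 35 11-hydroxy-16-ene compound (equatorial C11–OH, cis to C10 and trans to the C15–C16 bridge)
Conditions: SmI2, THF/i-PrOH, rt
Reagents that add atoms: none
Why: SmI2 reduces the ketone through a ketyl and an organosamarium that is protonated under thermodynamic control, which should give the equatorial alcohol because the axial epimer is pressed against the two-carbon bridge, and lactones are not reduced without water–amine activation.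

Step 23
Reactants: 35 11-hydroxy-16-ene compound
Product: 36 11,15-diol (allylic C15–OH; C15 configuration not relevant)
Conditions: SeO2 (0.5 equiv), t-BuOOH, CH2Cl2, rt
Reagents that add atoms: tert-butyl hydroperoxide, CC(C)(C)OO; selenium dioxide (oxygen carrier), O=[Se]=O
Why: Allylic oxidation (ene reaction, then [2,3]-shift) of the 1,1-disubstituted alkene at C15, its only allylic CH2, as is usual for 16-ene kauranoids.

Step 24
Reactants: 36 11,15-diol
Product: 37 11-hydroxy-15-oxo-16-ene compound (exocyclic enone)
Conditions: MnO2, CH2Cl2, rt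
Reagents that add atoms: none
Why: MnO2 oxidizes the allylic C15 alcohol selectively and leaves the saturated C11 alcohol untouched.

Step 25
Reactants: 37 exocyclic enone
Product: 39 CNP0555433.1 (target), via C17 pinacol boronate 38 (not isolated)
Conditions: B2pin2, CuCl (5 mol %), xantphos (5 mol %), NaOt-Bu (5 mol %), MeOH, THF, 0 °C; then NaBO3·4H2O, THF/H2O, 0 °C to rt
Reagents that add atoms: sodium perborate (oxygen on C17), [Na+].[O-]OB=O; bis(pinacolato)diboron (boron of 38 only), CC1(C)OB(OC1(C)C)B2OC(C)(C)C(C)(C)O2
Why: Copper-catalysed conjugate borylation puts boron on C17, methanol protonates the enolate at C16 on the open exo face of ring D (away from C11 and C12) so that H-16 is exo and the CH2 group endo as in the target, and perborate oxidizes the C–B bond with retention under conditions too mild to epimerize C16 or open the β-keto lactone.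

**Compound list**

1 | (2E)-penta-2,4-dien-1-ol | OC/C=C/C=C | starting material
2 | tert-butyl(dimethyl)[(2E)-penta-2,4-dien-1-yloxy]silane | C=C/C=C/CO[Si](C)(C)C(C)(C)C | intermediate
3 | 1,3-oxazolidin-2-one | O=C1NCCO1 | starting material
4 | ethyl (2E)-4-chloro-4-oxobut-2-enoate | CCOC(=O)/C=C/C(=O)Cl | starting material
5 | ethyl (2E)-4-oxo-4-(2-oxo-1,3-oxazolidin-3-yl)but-2-enoate | CCOC(=O)/C=C/C(=O)N1CCOC1=O | intermediate
6 | Diels–Alder adduct (cyclohexene; C4 ester, C5 imide, C10 CH2OTBS) | CCOC(=O)[C@H]1CC=C[C@H](CO[Si](C)(C)C(C)(C)C)[C@@H]1C(=O)N2CCOC2=O | intermediate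
7 | saturated imide | CCOC(=O)[C@H]1CCC[C@H](CO[Si](C)(C)C(C)(C)C)[C@@H]1C(=O)N2CCOC2=O | intermediate
8 | peroxy acid at C6 | CCOC(=O)[C@H]1CCC[C@H](CO[Si](C)(C)C(C)(C)C)[C@@H]1C(=O)OO | intermediate (not isolated)
9 | hemiester acid | CCOC(=O)[C@H]1CCC[C@H](CO[Si](C)(C)C(C)(C)C)[C@@H]1C(=O)O | intermediate
10 | dilithium enolate carboxylate of 9 | [Li+].[Li+].CCOC([O-])=C1CCC[C@H](CO[Si](C)(C)C(C)(C)C)[C@@H]1C(=O)[O-] | intermediate (not isolated)
11 | C4-methylated hemiester | CCOC(=O)[C@]1(C)CCC[C@H](CO[Si](C)(C)C(C)(C)C)[C@@H]1C(=O)O | intermediate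
12 | γ-hydroxy acid | C[C@@]1(CO)CCC[C@H](CO[Si](C)(C)C(C)(C)C)[C@@H]1C(=O)O | intermediate (not isolated)
13 | 6,19-lactone silyl ether | C[C@@]12CCC[C@H](CO[Si](C)(C)C(C)(C)C)[C@@H]1C(=O)OC2 | intermediate
14 | hydroxy lactone | C[C@@]12CCC[C@H](CO)[C@@H]1C(=O)OC2 | intermediate
15 | lactone aldehyde | C[C@@]12CCC[C@H](C=O)[C@@H]1C(=O)OC2 | intermediate
16 | diallyl acetal of 15 | C[C@@]12CCC[C@H](C(OCC=C)OCC=C)[C@@H]1C(=O)OC2 | intermediate (not isolated)
17 | allyl enol ether of 15 | C[C@@]12CCCC(=COCC=C)[C@@H]1C(=O)OC2 | intermediate (not isolated)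
18 | C10-quaternary allyl aldehyde | C[C@@]12CCC[C@](CC=C)(C=O)[C@@H]1C(=O)OC2 | intermediate
19 | diethyl 2-(prop-2-yn-1-yl)propanedioate | CCOC(=O)C(CC#C)C(=O)OCC | starting material
20 | 2-(prop-2-yn-1-yl)propanedioic acid | OC(=O)C(CC#C)C(=O)O | intermediate
21 | 2-methylidenepent-4-ynoic acid | C=C(CC#C)C(=O)O | intermediate
22 | 2-methylidenepent-4-ynoyl chloride | C=C(CC#C)C(=O)Cl | intermediate
23 | diisobutylaluminium alkoxide at O20 | C[C@@]12CCC[C@](CC=C)(CO[Al](CC(C)C)CC(C)C)[C@@H]1C(=O)OC2 | intermediate (not isolated)
24 | O20 2-propargylacrylate, C10 allyl | C[C@@]12CCC[C@](CC=C)(COC(=O)C(=C)CC#C)[C@@H]1C(=O)OC2 | intermediate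
25 | diol from the allyl group | C[C@@]12CCC[C@](CC(O)CO)(COC(=O)C(=C)CC#C)[C@@H]1C(=O)OC2 | intermediate (not isolated)
26 | C11 aldehyde | C[C@@]12CCC[C@](CC=O)(COC(=O)C(=C)CC#C)[C@@H]1C(=O)OC2 | intermediate
27 | C11 allylic alcohol (both epimers) | C[C@@]12CCC[C@](CC(O)C=C)(COC(=O)C(=C)CC#C)[C@@H]1C(=O)OC2 | intermediate
28 | vinyl ketone | C[C@@]12CCC[C@](CC(=O)C=C)(COC(=O)C(=C)CC#C)[C@@H]1C(=O)OC2 | intermediate
29 | (Z)-silyloxydiene acrylate | C[C@@]12CCC[C@](/C=C(\O[Si](C)(C)C(C)(C)C)C=C)(COC(=O)C(=C)CC#C)[C@@H]1C(=O)OC2 | intermediate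
30 | cycloadduct silyl enol ether | C[C@@]12CCC[C@]3(COC(=O)[C@@]4(CC#C)CCC=C(O[Si](C)(C)C(C)(C)C)[C@H]43)[C@@H]1C(=O)OC2 | intermediate (not isolated)
31 | keto dilactone (rings A, B, C) | C[C@@]12CCC[C@]3(COC(=O)[C@@]4(CC#C)CCCC(=O)[C@H]43)[C@@H]1C(=O)OC2 | intermediate
32 | enone (C11=O, C12=C13) | C[C@@]12CCC[C@]3(COC(=O)[C@@]4(CC#C)CC=CC(=O)[C@H]43)[C@@H]1C(=O)OC2 | intermediate
33 | vinylstannane | C[C@@]12CCC[C@]3(COC(=O)[C@@]45C[C@@H](CC(=O)[C@H]43)C(=C[Sn](CCCC)(CCCC)CCCC)C5)[C@@H]1C(=O)OC2 | intermediate (not isolated)
34 | 11-oxo-16-ene compound | C[C@@]12CCC[C@]3(COC(=O)[C@@]45C[C@@H](CC(=O)[C@H]43)C(=C)C5)[C@@H]1C(=O)OC2 | intermediate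
35 | 11-hydroxy-16-ene compound | C[C@@]12CCC[C@]3(COC(=O)[C@@]45C[C@@H](C[C@@H](O)[C@H]43)C(=C)C5)[C@@H]1C(=O)OC2 | intermediate
36 | 11,15-diol | C[C@@]12CCC[C@]3(COC(=O)[C@@]45C[C@@H](C[C@@H](O)[C@H]43)C(=C)C5O)[C@@H]1C(=O)OC2 | intermediate
37 | 11-hydroxy-15-oxo-16-ene compound | C[C@@]12CCC[C@]3(COC(=O)[C@@]45C[C@@H](C[C@@H](O)[C@H]43)C(=C)C5=O)[C@@H]1C(=O)OC2 | intermediate
38 | C17 pinacol boronate | C[C@@]12CCC[C@]3(COC(=O)[C@@]45C[C@@H](C[C@@H](O)[C@H]43)[C@@H](CB6OC(C)(C)C(C)(C)O6)C5=O)[C@@H]1C(=O)OC2 | intermediate (not isolated)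
39 | CNP0555433.1 | C[C@@]12CCC[C@]3(COC(=O)[C@@]45C[C@@H](C[C@@H](O)[C@H]43)[C@@H](CO)C5=O)[C@@H]1C(=O)OC2 | target

**Step count and risks**

Total step count: 25. Longest linear sequence: 21 steps (steps 1, 3 to 10 and 14 to 25).

Step 19. The cycloaddition may be too slow against the s-trans preference of the ester and the electronic bias of the silyloxydiene, so that thermal loss of the silyl dienol ether or closure through the exo arrangement competes. The fallback sets out from 27 and uses an unpolarized diene whose C13 terminus is electronically matched to C14. Dehydration of 27 with the Burgess reagent should give the (E)-1,3-diene F1. Thermolysis in toluene should give the cyclohexene-fused δ-lactone F2 (C11=C12). Epoxidation with m-CPBA gives the epoxide F3, opening at C12 with PhSeNa gives the hydroxy selenide F4, and selenoxide elimination with H2O2 gives the allylic alcohol F5 (C11–OH, C12=C13). Dess–Martin oxidation of F5 comes back to the route at enone 32.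

Step 10. The allyl group may be delivered to the concave face, syn to the lactone, which would give the C10 epimer. The fallback sets out from 15 and uses that same facial bias to place C20 instead of C9. Crossed aldol reaction of 15 with aqueous formaldehyde and K2CO3 should give the hydroxymethyl aldehyde F6, in which the new CH2OH is C20 and the old aldehyde carbon becomes C9. Wittig reaction with Ph3P=CHOMe gives the methyl enol ether F7, and acylation of O20 with 22 (pyridine, DMAP) gives the acrylate enol ether F8. Mild acid hydrolysis of F8 comes back to the route at aldehyde 26.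

Step 22. Protonation of the ketyl may show poor facial selectivity and leave the axial alcohol, or a lactone may be reduced. The fallback sets out from 34 and reaches the equatorial alcohol by inversion. NaBH4 should deliver hydride on the face remote from the C15–C16 bridge and give the axial 11-epi alcohol F9. Mitsunobu reaction with 4-nitrobenzoic acid, PPh3 and DIAD gives the inverted 4-nitrobenzoate F10. Methanolysis with K2CO3 in MeOH at 0 °C comes back to the route at 35.

Further compounds
F1 | step 19 | (E)-1,3-diene on C10 with O20 acrylate | C[C@@]12CCC[C@](/C=C/C=C)(COC(=O)C(=C)CC#C)[C@@H]1C(=O)OC2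
F2 | step 19 | cycloadduct with C11=C12 | C[C@@]12CCC[C@]3(COC(=O)[C@@]4(CC#C)CCC=C[C@H]43)[C@@H]1C(=O)OC2
F3 | step 19 | C11–C12 epoxide | C[C@@]12CCC[C@]3(COC(=O)[C@@]4(CC#C)CCC5OC5[C@H]43)[C@@H]1C(=O)OC2
F4 | step 19 | C11 hydroxy C12 phenyl selenide | C[C@@]12CCC[C@]3(COC(=O)[C@@]4(CC#C)CCC([Se]c5ccccc5)C(O)[C@H]43)[C@@H]1C(=O)OC2
F5 | step 19 | C11 allylic alcohol with C12=C13 | C[C@@]12CCC[C@]3(COC(=O)[C@@]4(CC#C)CC=CC(O)[C@H]43)[C@@H]1C(=O)OC2
F6 | step 10 | C10 hydroxymethyl aldehyde | C[C@@]12CCC[C@](C=O)(CO)[C@@H]1C(=O)OC2
F7 | step 10 | C10 methyl enol ether alcohol | C[C@@]12CCC[C@](C=COC)(CO)[C@@H]1C(=O)OC2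
F8 | step 10 | O20 acrylate methyl enol ether | C[C@@]12CCC[C@](C=COC)(COC(=O)C(=C)CC#C)[C@@H]1C(=O)OC2
F9 | step 22 | 11-epi alcohol (axial OH) | C[C@@]12CCC[C@]3(COC(=O)[C@@]45C[C@@H](C[C@H](O)[C@H]43)C(=C)C5)[C@@H]1C(=O)OC2
F10 | step 22 | C11 4-nitrobenzoate (inverted) | C[C@@]12CCC[C@]3(COC(=O)[C@@]45C[C@@H](C[C@@H](OC(=O)c6ccc(cc6)[N+](=O)[O-])[C@H]43)C(=C)C5)[C@@H]1C(=O)OC2
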